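(The constants used here are invented; the run is a simulation.)

Decide the nucleophile charge.

| flask | electrophile | nucleophile | solid base | time |
|---|---|---|---|---|
| oak | 1.0 M | 1.30 M | 1.20 M | 10 d |
| maple | 1.0 M | 1.70 M | 1.20 M | 10 d |

    electrophile + nucleophile → acid set free + target (k1 = 0.26 L mol⁻¹ h⁻¹)
    nucleophile + acid set free ⇌ protonated nucleophile, settled at all times (K2 = 1400 L mol⁻¹)
    acid set free + free base ⇌ salt of the base, settled at all times (K3 = 1.2 L mol⁻¹)
    acid set free → by-product carried off (k4 = 0.036 h⁻¹)
    solid base ⇌ free base, rate k5*(cs5 - [free base]) while solid is left; crystals form when [free base] > cs5 (cs5 = 0.38 M, k5 = 0.26 h⁻¹)
    electrophile + target → side product (k6 = 0.033 L mol⁻¹ h⁻¹)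

- in percentages every species weighs as the electrophile in it: one side product counts as two
- as a solid, counted per litre of solution: solid base
- at the start none of the solid base is in solution
- run time (oak): 10 d

- part of the electrophile that has reacted at the end, oak
- part of the electrophile that has reacted at the end, maple
- what raising the concentration of nucleophile from its lowest to its highest value here does to the part of the electrophile that has reacted (changes below 5 percentage points count as none) (it rises / it falls / no change)

Call the capacity, C, the electrophile that the main reaction (electrophile + nucleophile) can take from a nucleophile charge N: 0.650 M for oak and 0.850 M for maple, half of N. Reckon it so because each turnover sets free one acid, and that acid goes to a second nucleophile far more readily than to free base: equilibrium constant times concentration stands at 1800 for nucleophile as charged in oak, against 0.456 for free base at its solubility.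

Expect C to be reached early, since the main reaction's half-life for electrophile in oak, with the other concentrations as charged, 0.085 d, is far shorter than the 10 d allowed. Assume the main reaction stops there. With E the electrophile charge, E − C of electrophile stands against C of target, and the side reaction (electrophile + target), with constant k = 0.033 L mol⁻¹ h⁻¹, removes one of each. Their difference D = N − E therefore stays fixed, at 0.300 M in oak and 0.700 M in maple.

Integrate this second-order law over time t, setting r = ((E − C)/C) exp(−kDt). The electrophile left is Dr/(1 − r), with r = 0.0500 for oak and 6.90 × 10⁻⁴ for maple. So my reckoning gives 98.4% reacted for oak and >99.9% for maple. That gap of 1.5 percentage points is smaller than the 5 points that counts, so I expect no change. Conversion gives no ground for choosing, but D does: charge 1.70 M, for the target that stays.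

The forecast gives 98.8% (96.5% to 99.7%) for oak, 99.9% (99.3% to 100%) for maple and no change, holding that “the leftover electrophile is steadily consumed by reaction with the abundant target”.

The flask gives 99.8% for oak and >99.9% for maple, a change of 0.23 points, so no change. In maple at 0.0748 d, the main reaction uses electrophile 16 times as fast as the side reaction, yet the side reaction's half-life for electrophile at that moment, 2.1 d, is shorter than the 10 d allowed. Maple ends with 69.4% target against the 70.0% reckoned as D, oak with 41.5% against 30.0%. A neighbour of maple charged with 0.68 M of nucleophile has C = 0.340 M, less than its E − C, and it ends with 15.3% electrophile and 7.87% target.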